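**Retrosynthetic overview**
1. Target 29 ⇒ C1-formyl eudesmane 23 + dearomatised acylphloroglucinol 27. The CH2 bridge is made last by an intermolecular Knoevenagel (aldol-type) condensation with in-situ conjugate hydride reduction.
2. 27 ⇒ phloroglucinol + isovaleryl chloride (Friedel–Crafts acylation, then dearomative gem-dimethylation).
3. 23 ⇒ 1-ketone 21 (one-carbon homologation) ⇒ homoallylic alcohol 18 (OH-directed epoxidation and hydride opening give the C4 carbinol) ⇒ cross-conjugated dienone 11 (C1 oxygen by nucleophilic epoxidation, C5–H by dissolving-metal reduction).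
4. 11 ⇒ (−)-α-cyperone 9 ⇒ (S)-carvone 1 + ethyl vinyl ketone 5. An auxiliary-controlled Michael addition sets the quaternary C10, then aldol condensation closes ring A.
5. Ring order: ring B comes from carvone, ring A is annulated onto it, and the separately made acylphloroglucinol-derived ring is attached last.

Assumption: eudesmane numbering is used for the decalin compounds (C14 = angular methyl on C10, C15 = methyl on C4) with CIP descriptors written out, and keto/enol tautomers of the triketone ring count as one compound.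

**Step 1**
Reactants: 1 (S)-(+)-carvone
Product: 2 (2S,5S)-dihydrocarvone (a little 2R epimer is present)
Conditions: LiBH(s-Bu)3 (1.1 equiv), THF, −78 °C; H2O quench
Reagents that add atoms: none
Why: Conjugate (1,4) hydride reduction of the β-unsubstituted cyclohexenone leaves C5 and the isopropenyl group untouched, and the C2 epimer ratio does not matter because C2 is rebuilt in step 3.

**Step 2**
Reactants: 2 (2S,5S)-dihydrocarvone; 3 (S)-(−)-1-phenylethylamine
Product: 4 (2S,5S)-2-methyl-N-[(1S)-1-phenylethyl]-5-(prop-1-en-2-yl)cyclohexan-1-imine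
Conditions: p-TsOH (1 mol%), toluene, reflux, Dean–Stark
Reagents that add atoms: none
Why: Acid-catalysed imine condensation driven by azeotropic removal of water installs the chiral amine that controls the next step.

**Step 3**
Reactants: 4 ketimine; 5 ethyl vinyl ketone (pent-1-en-3-one)
Product: 7 (2R,5S)-2-methyl-2-(3-oxopentyl)-5-(prop-1-en-2-yl)cyclohexan-1-one, via Michael-adduct imine 6 (not isolated)
Conditions: 5 (1.5 equiv), THF, 40 °C, 4 d; then 10% aq AcOH, rt
Reagents that add atoms: water, O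
Why: In this d'Angelo-type asymmetric Michael addition the more substituted secondary enamine tautomer of 4 adds to the enone through a cyclic aza-ene-like transition state on the face away from the auxiliary phenyl group, which sets the quaternary carbon (future C10) as R with its methyl cis to the isopropenyl group, and mild hydrolysis then frees the 1,5-diketone.

**Step 4**
Reactants: 7 1,5-diketone
Product: 9 (−)-α-cyperone [(4aR,7S)-1,4a-dimethyl-7-(prop-1-en-2-yl)-4,4a,5,6,7,8-hexahydronaphthalen-2(3H)-one], via aldol ketol 8 (not isolated)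
Conditions: NaOMe (1.5 equiv), MeOH, rt → 60 °C
Reagents that add atoms: none
Why: Intramolecular aldol condensation (second stage of the Robinson annulation) closes ring A and E1cB dehydration gives the tetrasubstituted enone, so no new stereocentre is kept.

**Step 5**
Reactants: 9 (−)-α-cyperone
Product: 11 (4aR,7S)-1,4a-dimethyl-7-(prop-1-en-2-yl)-5,6,7,8-tetrahydronaphthalen-2(4aH)-one (eudesma-1,4,11-trien-3-one), via trimethylsilyl dienol ether 10 (not isolated)
Conditions: LiN(i-Pr)2 (1.2 equiv), THF, −78 °C; Me3SiCl; then Pd(OAc)2 (1.1 equiv), MeCN, rt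
Reagents that add atoms: none
Why: Kinetic deprotonation at C2 gives the cross-conjugated dienolate, whose silyl ether undergoes Saegusa–Ito oxidation to the C1=C2 double bond without touching the isopropenyl group.

**Step 6**
Reactants: 11 dienone
Product: 12 (1S,2S,7S,10S)-1,2-epoxyeudesma-4,11-dien-3-one
Conditions: 30% H2O2, NaOH (aq), MeOH, 0 °C → rt
Reagents that add atoms: hydrogen peroxide, OO
Why: Weitz–Scheffer nucleophilic epoxidation attacks only the less substituted enone double bond, and hydroperoxide adds to C1 on the face opposite the angular C14 methyl, which sets C1 and C2.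

**Step 7**
Reactants: 12 epoxy enone
Product: 13 (1R,7S,10S)-1-hydroxyeudesma-4,11-dien-3-one
Conditions: SmI2 (2.5 equiv), THF/MeOH, −90 °C
Reagents that add atoms: none
Why: Single-electron reductive opening of the α,β-epoxy ketone cleaves the C2–O bond next to the carbonyl and gives the β-hydroxy ketone with the C1 oxygen configuration unchanged.

**Step 8**
Reactants: 13 hydroxy enone
Product: 14 (1R,7S,10S)-1-(tert-butyldimethylsilyloxy)eudesma-4,11-dien-3-one
Conditions: TBSOTf (1.5 equiv), 2,6-lutidine, CH2Cl2, −78 → 0 °C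
Reagents that add atoms: tert-butyldimethylsilyl trifluoromethanesulfonate, CC(C)(C)[Si](C)(C)OS(=O)(=O)C(F)(F)F
Why: Silyl ether formation with the reactive silyl triflate protects the hindered axial β-hydroxyl against elimination and against O-triflation in step 9.

**Step 9**
Reactants: 14 silyl ether enone
Product: 16 (1R,5S,7S,10S)-1-(tert-butyldimethylsilyloxy)eudesma-3,11-dien-3-yl trifluoromethanesulfonate, via lithium enolate 15 (not isolated)
Conditions: Li (3 equiv), NH3(l)/THF, t-BuOH (1.0 equiv), −78 °C; isoprene; evaporate NH3; PhNTf2 (1.5 equiv), THF, 0 °C → rt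
Reagents that add atoms: N-phenylbis(trifluoromethanesulfonimide), O=S(=O)(N(c1ccccc1)S(=O)(=O)C(F)(F)F)C(F)(F)F
Why: Dissolving-metal (Birch-type) reduction of the enone protonates the C5 carbanion axially on the face opposite the angular methyl to give the trans ring fusion, and the regiospecific C3–C4 enolate is trapped as its enol triflate.

**Step 10**
Reactants: 16 enol triflate
Product: 17 (1R,5R,7S,10S)-1-(tert-butyldimethylsilyloxy)eudesma-3,11-diene
Conditions: Pd(OAc)2 (5 mol%), PPh3 (10 mol%), Bu3N (3 equiv), HCO2H (2 equiv), DMF, 60 °C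
Reagents that add atoms: none
Why: Palladium-catalysed formate hydrogenolysis of the vinyl triflate replaces OTf by H with the double bond fixed at C3=C4 and the isopropenyl group untouched.

**Step 11**
Reactants: 17 silyl ether diene
Product: 18 (1R,5R,7S,10S)-eudesma-3,11-dien-1-ol
Conditions: Bu4NF (3 equiv), THF, 50 °C
Reagents that add atoms: none
Why: Fluoride-mediated desilylation frees the axial C1 hydroxyl, which sits homoallylic to C3=C4 on the face opposite the angular methyl.

**Step 12**
Reactants: 18 homoallylic alcohol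
Product: 19 (1R,3S,4R,5S,7S,10S)-3,4-epoxyeudesm-11-en-1-ol
Conditions: VO(acac)2 (5 mol%), t-BuOOH (1.5 equiv), CH2Cl2, rt → 40 °C
Reagents that add atoms: tert-butyl hydroperoxide, CC(C)(C)OO
Why: Hydroxyl-directed vanadium-catalysed epoxidation of the cyclohex-3-en-1-ol unit delivers oxygen syn to the C1 hydroxyl (anti to the angular methyl), which sets C3 and C4 and leaves the undirected isopropenyl group alone.

**Step 13**
Reactants: 19 epoxy alcohol
Product: 20 (1R,4S,5S,7S,10S)-eudesm-11-ene-1,4-diol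
Conditions: LiBHEt3 (4 equiv), THF, 0 → 60 °C; aq NH4Cl
Reagents that add atoms: none
Why: SN2 hydride opening of the trisubstituted epoxide at the less hindered secondary C3 keeps the C4–O bond and gives the tertiary carbinol with its hydroxyl equatorial and anti to the angular methyl.

**Step 14**
Reactants: 20 diol
Product: 21 (4S,5S,7S,10S)-4-hydroxyeudesm-11-en-1-one
Conditions: Dess–Martin periodinane (1.3 equiv), NaHCO3, CH2Cl2, 0 °C → rt
Reagents that add atoms: none
Why: Dess–Martin oxidation converts the secondary C1 alcohol into the ketone while the tertiary C4 alcohol cannot be oxidised.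

**Step 15**
Reactants: 21 hydroxy ketone
Product: 22 (4S,5S,7S,10S)-1-(methoxymethylidene)eudesm-11-en-4-ol (E/Z mixture)
Conditions: Ph3P(CH2OMe)Cl (4 equiv), KN(SiMe3)2 (4 equiv), THF, 0 → 50 °C
Reagents that add atoms: (methoxymethyl)triphenylphosphonium chloride, COC[P+](c1ccccc1)(c1ccccc1)c1ccccc1.[Cl-]
Why: Wittig methoxymethylenation with an excess of the small ylide homologates the hindered C1 ketone by one carbon, and the tertiary alkoxide formed in the flask does not interfere.

**Step 16**
Reactants: 22 enol ether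
Product: 23 (1S,4S,5S,7S,10S)-4-hydroxyeudesm-11-ene-1-carbaldehyde
Conditions: 2 M HCl/THF (1:4), 0 °C → rt
Reagents that add atoms: water, O
Why: Acid hydrolysis of the enol ether protonates C1 axially from the face opposite the adjacent angular methyl, so the formyl group ends equatorial and cis to that methyl, which is also the slightly more stable epimer.

**Step 17**
Reactants: 24 phloroglucinol; 25 isovaleryl chloride
Product: 26 3-methyl-1-(2,4,6-trihydroxyphenyl)butan-1-one
Conditions: AlCl3 (4 equiv), PhNO2/CH2Cl2, 0 → 50 °C; aq HCl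
Reagents that add atoms: none
Why: Friedel–Crafts C-acylation of the activated arene stops at mono-acylation because the acyl group deactivates the ring.

**Step 18**
Reactants: 26 acylphloroglucinol
Product: 27 3,5-dihydroxy-6,6-dimethyl-2-(3-methylbutanoyl)cyclohexa-2,4-dien-1-one
Conditions: NaOMe (3.0 equiv), MeI (2.2 equiv), MeOH, 0 °C → rt; aq HCl
Reagents that add atoms: iodomethane, CI
Why: In this dearomative double C-methylation the first methyl makes its carbon the most nucleophilic site, so the second methyl enters at the same carbon and gives the gem-dimethyl cyclic triketone.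

**Step 19**
Reactants: 23 aldehyde; 27 dearomatised acylphloroglucinol
Product: 29 target compound CNP0490948.1, via Knoevenagel alkylidene 28 (not isolated)
Conditions: diethyl 2,6-dimethyl-1,4-dihydropyridine-3,5-dicarboxylate (Hantzsch ester, 1.2 equiv), L-proline (20 mol%), CH2Cl2, rt
Reagents that add atoms: none
Why: Intermolecular Knoevenagel (aldol-type) condensation of the aldehyde with the only free ring carbon of the vinylogous acid gives an o-quinone-methide-like alkylidene that is reduced at once by conjugate hydride transfer from the Hantzsch ester (three-component reductive alkylation), forming the CH2 bridge without touching C1.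

**Compound list**
1 | (S)-(+)-carvone | C=C(C)[C@H]1CC=C(C)C(=O)C1 | starting material
2 | (2S,5S)-dihydrocarvone (major C2 epimer) | C=C(C)[C@H]1CC[C@H](C)C(=O)C1 | intermediate
3 | (S)-(−)-1-phenylethylamine | C[C@H](N)c1ccccc1 | starting material
4 | (2S,5S)-2-methyl-N-[(1S)-1-phenylethyl]-5-(prop-1-en-2-yl)cyclohexan-1-imine | C=C(C)[C@H]1CC[C@H](C)C(=N[C@@H](C)c2ccccc2)C1 | intermediate
5 | ethyl vinyl ketone (pent-1-en-3-one) | C=CC(=O)CC | starting material
6 | 1-[(1R,4S)-1-methyl-2-{[(1S)-1-phenylethyl]imino}-4-(prop-1-en-2-yl)cyclohexyl]pentan-3-one | C=C(C)[C@H]1CC[C@](C)(CCC(=O)CC)C(=N[C@@H](C)c2ccccc2)C1 | intermediate (not isolated)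
7 | (2R,5S)-2-methyl-2-(3-oxopentyl)-5-(prop-1-en-2-yl)cyclohexan-1-one | C=C(C)[C@H]1CC[C@](C)(CCC(=O)CC)C(=O)C1 | intermediate
8 | (4aR,7S)-8a-hydroxy-1,4a-dimethyl-7-(prop-1-en-2-yl)octahydronaphthalen-2(1H)-one (epimers at C1 and C8a) | C=C(C)[C@H]1CC[C@]2(C)CCC(=O)C(C)C2(O)C1 | intermediate (not isolated)
9 | (−)-α-cyperone, (4aR,7S)-1,4a-dimethyl-7-(prop-1-en-2-yl)-4,4a,5,6,7,8-hexahydronaphthalen-2(3H)-one | C=C(C)[C@H]1CC[C@]2(C)CCC(=O)C(C)=C2C1 | intermediate
10 | (4aR,7S)-1,4a-dimethyl-7-(prop-1-en-2-yl)-2-(trimethylsilyloxy)-4,4a,5,6,7,8-hexahydronaphthalene | C=C(C)[C@H]1CC[C@]2(C)CC=C(O[Si](C)(C)C)C(C)=C2C1 | intermediate (not isolated)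
11 | (4aR,7S)-1,4a-dimethyl-7-(prop-1-en-2-yl)-5,6,7,8-tetrahydronaphthalen-2(4aH)-one | C=C(C)[C@H]1CC[C@]2(C)C=CC(=O)C(C)=C2C1 | intermediate
12 | (1S,2S,7S,10S)-1,2-epoxyeudesma-4,11-dien-3-one (epoxide anti to C14) | C=C(C)[C@H]1CC[C@]2(C)[C@@H]3O[C@@H]3C(=O)C(C)=C2C1 | intermediate
13 | (1R,7S,10S)-1-hydroxyeudesma-4,11-dien-3-one (OH anti to C14) | C=C(C)[C@H]1CC[C@]2(C)[C@H](O)CC(=O)C(C)=C2C1 | intermediate
14 | (1R,7S,10S)-1-(tert-butyldimethylsilyloxy)eudesma-4,11-dien-3-one | C=C(C)[C@H]1CC[C@]2(C)[C@H](O[Si](C)(C)C(C)(C)C)CC(=O)C(C)=C2C1 | intermediate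
15 | lithium (1R,5S,7S,10S)-1-(tert-butyldimethylsilyloxy)eudesma-3,11-dien-3-olate | C=C(C)[C@H]1CC[C@]2(C)[C@H](O[Si](C)(C)C(C)(C)C)CC([O-])=C(C)[C@H]2C1.[Li+] | intermediate (not isolated)
16 | (1R,5S,7S,10S)-1-(tert-butyldimethylsilyloxy)eudesma-3,11-dien-3-yl trifluoromethanesulfonate | C=C(C)[C@H]1CC[C@]2(C)[C@H](O[Si](C)(C)C(C)(C)C)CC(OS(=O)(=O)C(F)(F)F)=C(C)[C@H]2C1 | intermediate
17 | (1R,5R,7S,10S)-1-(tert-butyldimethylsilyloxy)eudesma-3,11-diene | C=C(C)[C@H]1CC[C@]2(C)[C@H](O[Si](C)(C)C(C)(C)C)CC=C(C)[C@H]2C1 | intermediate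
18 | (1R,5R,7S,10S)-eudesma-3,11-dien-1-ol | C=C(C)[C@H]1CC[C@]2(C)[C@H](O)CC=C(C)[C@H]2C1 | intermediate
19 | (1R,3S,4R,5S,7S,10S)-3,4-epoxyeudesm-11-en-1-ol (epoxide syn to 1-OH) | C=C(C)[C@H]1CC[C@]2(C)[C@H](O)C[C@@H]3O[C@]3(C)[C@H]2C1 | intermediate
20 | (1R,4S,5S,7S,10S)-eudesm-11-ene-1,4-diol | C=C(C)[C@H]1CC[C@]2(C)[C@H](O)CC[C@](C)(O)[C@H]2C1 | intermediate
21 | (4S,5S,7S,10S)-4-hydroxyeudesm-11-en-1-one | C=C(C)[C@H]1CC[C@]2(C)C(=O)CC[C@](C)(O)[C@H]2C1 | intermediate
22 | (4S,5S,7S,10S)-1-(methoxymethylidene)eudesm-11-en-4-ol (E/Z mixture) | C=C(C)[C@H]1CC[C@]2(C)C(=COC)CC[C@](C)(O)[C@H]2C1 | intermediate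
23 | (1S,4S,5S,7S,10S)-4-hydroxyeudesm-11-ene-1-carbaldehyde (CHO equatorial, cis to C14) | C=C(C)[C@H]1CC[C@]2(C)[C@@H](C=O)CC[C@](C)(O)[C@H]2C1 | intermediate
24 | phloroglucinol (benzene-1,3,5-triol) | Oc1cc(O)cc(O)c1 | starting material
25 | isovaleryl chloride (3-methylbutanoyl chloride) | CC(C)CC(=O)Cl | starting material
26 | 3-methyl-1-(2,4,6-trihydroxyphenyl)butan-1-one | CC(C)CC(=O)c1c(O)cc(O)cc1O | intermediate
27 | 3,5-dihydroxy-6,6-dimethyl-2-(3-methylbutanoyl)cyclohexa-2,4-dien-1-one | CC(C)CC(=O)C1=C(O)C=C(O)C(C)(C)C1=O | intermediate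
28 | 5-hydroxy-4-{[(1R,4S,5S,7S,10R)-4-hydroxyeudesm-11-en-1-yl]methylidene}-2,2-dimethyl-6-(3-methylbutanoyl)cyclohex-5-ene-1,3-dione | C=C(C)[C@H]1CC[C@]2(C)[C@@H](C=C3C(=O)C(C)(C)C(=O)C(C(=O)CC(C)C)=C3O)CC[C@](C)(O)[C@H]2C1 | intermediate (not isolated)
29 | 3,5-dihydroxy-4-{[(1R,4S,5S,7S,10R)-4-hydroxyeudesm-11-en-1-yl]methyl}-6,6-dimethyl-2-(3-methylbutanoyl)cyclohexa-2,4-dien-1-one | C=C(C)[C@H]1CC[C@]2(C)[C@@H](CC3=C(O)C(C)(C)C(=O)C(C(=O)CC(C)C)=C3O)CC[C@](C)(O)[C@H]2C1 | target

**Step count and risks**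
Total steps: 19. Longest linear sequence: 17 steps (steps 1–16 and 19, from (S)-carvone); steps 17–18 run in parallel.

Most likely to fail, first: step 19. The aldehyde is neopentyl-like, so condensation may be slow; a second molecule of 27 may add to alkylidene 28; and amine catalysis could epimerise C1. The fallback sets out from 23 (with 27) and comes back at 29. A three-component Knoevenagel/thia-Michael coupling with thiophenol (piperidinium acetate cat., CH2Cl2) traps the alkylidene as the isolable phenylthio adduct of 29 F4. Radical desulfurisation with Bu3SnH and AIBN (toluene, 80 °C) then gives 29.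

Second: step 15. The C1 ketone is flanked by the quaternary C10 and may enolise instead of olefinating. The fallback sets out from 21 and comes back at 23. Corey–Chaykovsky reaction with dimethylsulfonium methylide (Me3SI, KN(SiMe3)2, THF, 0 °C) adds CH2 axially, anti to the angular methyl, to give (1S,4S,5S,7S,10S)-4-hydroxyeudesm-11-ene-1-spiro-2'-oxirane F3. MgBr2·OEt2 (or BF3·OEt2 at −78 °C) in CH2Cl2 then induces a Meinwald rearrangement in which hydride migrates to C1 with inversion, giving the equatorial aldehyde 23 directly.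

Third: step 9. Enolate trapping in the one-pot reductive triflation may be incomplete, or the ring fusion may form as a mixture beside the axial silyloxy group. The fallback sets out from 14 and comes back at 16. Li/NH3 reduction of 14 with NH4Cl quench gives the purifiable trans-fused ketone (1R,4R,5R,7S,10S)-1-(tert-butyldimethylsilyloxy)eudesm-11-en-3-one F1. Equilibrating silylation (Me3SiCl, NaI, Et3N, MeCN) converts it into the more substituted enol ether (1R,5S,7S,10S)-1-(tert-butyldimethylsilyloxy)-3-(trimethylsilyloxy)eudesma-3,11-diene F2. MeLi (THF, 0 °C) cleaves F2 to lithium enolate 15, and PhNTf2 then gives 16.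

**Further compounds**
F1 | step 9 | (1R,4R,5R,7S,10S)-1-(tert-butyldimethylsilyloxy)eudesm-11-en-3-one | C=C(C)[C@H]1CC[C@]2(C)[C@H](O[Si](C)(C)C(C)(C)C)CC(=O)[C@H](C)[C@H]2C1
F2 | step 9 | (1R,5S,7S,10S)-1-(tert-butyldimethylsilyloxy)-3-(trimethylsilyloxy)eudesma-3,11-diene | C=C(C)[C@H]1CC[C@]2(C)[C@H](O[Si](C)(C)C(C)(C)C)CC(O[Si](C)(C)C)=C(C)[C@H]2C1
F3 | step 15 | (1S,4S,5S,7S,10S)-4-hydroxyeudesm-11-ene-1-spiro-2'-oxirane (oxirane CH2 anti to C14) | C=C(C)[C@H]1CC[C@]2(C)[C@]3(CO3)CC[C@](C)(O)[C@H]2C1
F4 | step 19 | phenylthio adduct of 29 (PhS on the bridging carbon, both epimers there) | C=C(C)[C@H]1CC[C@]2(C)[C@@H](C(Sc4ccccc4)C3=C(O)C(C)(C)C(=O)C(C(=O)CC(C)C)=C3O)CC[C@](C)(O)[C@H]2C1
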